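**Plan**

- Retrosynthesis (guaiane numbering: C1 ring-fusion CH, C2 CH2, C3 C=O, C4=C5, C6 CH2, C7, C8–O, C9 CH2, C10–Me, C11 the oxygenated side-chain carbon): the C11 acetate and C8 propionate C–O bonds are cut first, then C7–C8 together with C11–O (Prins closure), then the prenyl C7=C11 bond (cross-metathesis), C5–C6 (allyl addition with carbonyl transposition) and last C1–C10 (Mukaiyama–Michael addition).
- Forward: the five-membered ring is present from the start (3-ethoxy-2-methylcyclopent-2-enone); the C10–C9–C8 chain is joined at C1, the C6–C7 unit at C5, the alkene is extended to prenyl, and the seven-membered ring closes in step 6; the two acylations follow.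
- Enabling feature: on the seven-membered ring (C1, C5, C6, C7, C8, C9, C10) the C8 carbinol, C7 with its exocyclic oxygenated C11, and the C10 methyl repeat the 1,3-diol pattern of p-menthane-3,8-diol. C7–C8 can therefore come from a C8 aldehyde and a C7=C11 alkene, which the cyclopentenone ring holds side by side through C1 and C5.
- Stereochemistry: C10 from the imidazolidinone catalyst, C1 from the relative topicity of the same addition, C7 and C8 from the twist-chair transition state of the ring closure under control of C10 and C1.

Key step: step 6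

Remark: diene 3 is a cyclopentadiene that can isomerise by 1,5-hydrogen shift, so it is assumed to be prepared and used below −20 °C without storage.

Step 1
Reactants: 1 3-ethoxy-2-methylcyclopent-2-en-1-one
Product: 3 1-ethoxy-2-methyl-3-(tert-butyldimethylsilyloxy)cyclopenta-1,3-diene, via lithium enolate 2 (not isolated)
Conditions: LiN(iPr)2, THF, −78 °C; then TBSCl, DMPU, −78 to −20 °C; cold pentane/NaHCO3 work-up, used at once
Reagents that add atoms: tert-butyldimethylsilyl chloride, CC(C)(C)[Si](C)(C)Cl
Why: Kinetic deprotonation of a vinylogous ester by a lithium amide takes place at the α′-CH2, and O-silylation of the cross-conjugated enolate gives the 1-alkoxy-3-silyloxy diene (silyl enol ether formation); no stereocentre is formed.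

Step 2
Reactants: 3 1-ethoxy-2-methyl-3-(tert-butyldimethylsilyloxy)cyclopenta-1,3-diene, 4 (E)-but-2-enal
Product: 5 (3S)-3-[(1R)-4-ethoxy-3-methyl-2-oxocyclopent-3-en-1-yl]butanal
Conditions: (2R,5R)-5-benzyl-2-tert-butyl-3-methylimidazolidin-4-one (20 mol %), 2,4-dinitrobenzoic acid (20 mol %), H2O (2 equiv), CH2Cl2, −50 °C
Reagents that add atoms: none
Why: Iminium-catalysed Mukaiyama–Michael addition, in which the benzyl group of the (2R,5R)-imidazolidinone shields one face of the E-iminium ion of 4 so that the nucleophilic CH= carbon of diene 3 adds to the open face and sets the side-chain centre (C10) as S, while a synclinal approach of the two double bonds with the β-hydrogen of the iminium ion over the five-membered ring and the methyl group turned outward sets the ring centre (C1) as R, and loss of the silyl group to water restores the vinylogous ester.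

Step 3
Reactants: 5 (3S)-3-[(1R)-4-ethoxy-3-methyl-2-oxocyclopent-3-en-1-yl]butanal
Product: 6 (5R)-5-[(2S)-4,4-diethoxybutan-2-yl]-3-ethoxy-2-methylcyclopent-2-en-1-one
Conditions: HC(OEt)3, PPTS (cat.), EtOH, 0 °C to rt
Reagents that add atoms: triethyl orthoformate, CCOC(OCC)OCC
Why: Acid-catalysed acetalisation with the orthoformate as water scavenger masks the aldehyde for the Grignard step; the vinylogous ester carbonyl does not react, ethoxy exchange at the enol ether is degenerate, and the mild acid should leave the α-centre C1 untouched.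

Step 4
Reactants: 6 (5R)-5-[(2S)-4,4-diethoxybutan-2-yl]-3-ethoxy-2-methylcyclopent-2-en-1-one, 7 allylmagnesium bromide
Product: 9 (3S)-3-[(1R)-3-methyl-4-oxo-2-(prop-2-en-1-yl)cyclopent-2-en-1-yl]butanal, via tertiary allyl carbinol 8 (not isolated)
Conditions: CH2=CHCH2MgBr, THF, −78 °C; then 1 M aq. HCl, THF, 0 °C to rt
Reagents that add atoms: water, O
Why: 1,2-Addition of the allyl Grignard reagent to the vinylogous ester carbonyl and acid treatment of the tertiary carbinol (Stork–Danheiser transposition: enol ether hydrolysis and loss of water) place the allyl group on the enone β-carbon C5 and the carbonyl on C3, the same acid frees the C8 aldehyde, and C1 and C10 are not involved (C1 stops being α to a carbonyl once the enone forms).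

Step 5
Reactants: 9 (3S)-3-[(1R)-3-methyl-4-oxo-2-(prop-2-en-1-yl)cyclopent-2-en-1-yl]butanal, 10 2-methylbut-2-ene
Product: 11 (3S)-3-[(1R)-3-methyl-2-(3-methylbut-2-en-1-yl)-4-oxocyclopent-2-en-1-yl]butanal
Conditions: second-generation Grubbs catalyst RuCl2(=CHPh)(H2IMes)(PCy3) (5 mol %), 10 (excess), CH2Cl2, 35 °C
Reagents that add atoms: none
Why: Olefin cross-metathesis of the monosubstituted allyl alkene with excess 2-methylbut-2-ene is the standard allyl-to-prenyl conversion and releases propene, while the tetrasubstituted enone alkene is inert and no stereocentre is touched.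

Step 6
Reactants: 11 (3S)-3-[(1R)-3-methyl-2-(3-methylbut-2-en-1-yl)-4-oxocyclopent-2-en-1-yl]butanal
Product: 12 (1R,7S,8R,10S)-8,11-dihydroxyguai-4-en-3-one
Conditions: 0.5 M aq. H2SO4–THF (1:1), 45 °C
Reagents that add atoms: water, O
Why: Protonation of the C8 aldehyde makes it electrophilic enough to be attacked by C7 of the trisubstituted C7=C11 alkene (Markovnikov), which forms the C7–C8 bond and a tertiary C11 cation that water captures to give the 8,11-diol, i.e. an intramolecular Prins cyclisation with hydration. The closest known reaction is the dilute-acid cyclisation of citronellal to p-menthane-3,8-diol, here run one ring size larger. The seven-membered ring (C1, C5, C6, C7, C8, C9, C10) closes 7-exo-trig at the carbonyl carbon, the alkene reacting through its inner carbon so that C11 stays exocyclic; the planar cyclopentenone holds the C1 and C5 side chains on one edge, which offsets the entropic cost of the medium ring. C7 is controlled by the existing C1 and C10 centres through a twist-chair transition state (C9 isoclinal) in which the C10 methyl and the developing C7–C11 unit are pseudo-equatorial, which should give 7S. C8 is controlled by the preference of the small protonated carbonyl oxygen for the pseudo-axial position next to the developing cation (as in the cis-diol from citronellal), which should give 8R, i.e. hydroxyl, side chain and C10 methyl all cis. The step needs chemoselectivity for the aldehyde–prenyl pair and Markovnikov regioselectivity: the tetrasubstituted, electron-poor enone alkene is not nucleophilic and survives dilute aqueous acid, and only attack through C7 leads to a tertiary cation.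

Step 7
Reactants: 12 (1R,7S,8R,10S)-8,11-dihydroxyguai-4-en-3-one
Product: 13 (1R,7S,8R,10S)-11-hydroxy-3-oxoguai-4-en-8-yl propanoate
Conditions: (EtCO)2O, pyridine, DMAP (cat.), CH2Cl2, 0 °C
Reagents that add atoms: propionic anhydride, CCC(=O)OC(=O)CC
Why: DMAP-catalysed acylation distinguishes the secondary C8 hydroxyl from the hindered tertiary C11 hydroxyl by rate, so only the C8 propionate should form and no stereocentre is touched.

Step 8
Reactants: 13 (1R,7S,8R,10S)-11-hydroxy-3-oxoguai-4-en-8-yl propanoate
Product: 14 (1R,7S,8R,10S)-11-acetoxy-3-oxoguai-4-en-8-yl propanoate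
Conditions: Ac2O, Sc(OTf)3 (2 mol %), MeCN, −20 °C
Reagents that add atoms: acetic anhydride, CC(=O)OC(C)=O
Why: Lewis-acid-catalysed acylation, in which Sc(OTf)3 activates the anhydride strongly enough to esterify a tertiary alcohol at low temperature, where ionisation and elimination at C11 are slow, and which leaves the C8 ester and all stereocentres unchanged.

**Compound list**

1 | 3-ethoxy-2-methylcyclopent-2-en-1-one | CCOC1=C(C)C(=O)CC1 | starting material
2 | lithium 4-ethoxy-5-methylcyclopenta-1,4-dien-1-olate (lithium enolate of 1, not isolated) | [Li+].CCOC1=C(C)C([O-])=CC1 | intermediate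
3 | 1-ethoxy-2-methyl-3-(tert-butyldimethylsilyloxy)cyclopenta-1,3-diene | CCOC1=C(C)C(O[Si](C)(C)C(C)(C)C)=CC1 | intermediate
4 | (E)-but-2-enal (crotonaldehyde) | C/C=C/C=O | starting material
5 | (3S)-3-[(1R)-4-ethoxy-3-methyl-2-oxocyclopent-3-en-1-yl]butanal | CCOC1=C(C)C(=O)[C@@H]([C@@H](C)CC=O)C1 | intermediate
6 | (5R)-5-[(2S)-4,4-diethoxybutan-2-yl]-3-ethoxy-2-methylcyclopent-2-en-1-one | CCOC1=C(C)C(=O)[C@@H]([C@@H](C)CC(OCC)OCC)C1 | intermediate
7 | allylmagnesium bromide | C=CC[Mg]Br | starting material
8 | (5R)-5-[(2S)-4,4-diethoxybutan-2-yl]-3-ethoxy-2-methyl-1-(prop-2-en-1-yl)cyclopent-2-en-1-ol (both C1 epimers, not isolated) | CCOC1=C(C)C(O)(CC=C)[C@@H]([C@@H](C)CC(OCC)OCC)C1 | intermediate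
9 | (3S)-3-[(1R)-3-methyl-4-oxo-2-(prop-2-en-1-yl)cyclopent-2-en-1-yl]butanal | O=CC[C@H](C)[C@H]1CC(=O)C(C)=C1CC=C | intermediate
10 | 2-methylbut-2-ene | CC=C(C)C | starting material
11 | (3S)-3-[(1R)-3-methyl-2-(3-methylbut-2-en-1-yl)-4-oxocyclopent-2-en-1-yl]butanal | O=CC[C@H](C)[C@H]1CC(=O)C(C)=C1CC=C(C)C | intermediate
12 | (1R,7S,8R,10S)-8,11-dihydroxyguai-4-en-3-one, i.e. (5S,6R,8S,8aR)-6-hydroxy-5-(2-hydroxypropan-2-yl)-3,8-dimethyl-4,5,6,7,8,8a-hexahydroazulen-2(1H)-one | O[C@@H]1C[C@H](C)[C@H]2CC(=O)C(C)=C2C[C@@H]1C(C)(C)O | intermediate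
13 | (1R,7S,8R,10S)-11-hydroxy-3-oxoguai-4-en-8-yl propanoate | CCC(=O)O[C@@H]1C[C@H](C)[C@H]2CC(=O)C(C)=C2C[C@@H]1C(C)(C)O | intermediate
14 | (1R,7S,8R,10S)-11-acetoxy-3-oxoguai-4-en-8-yl propanoate | CCC(=O)O[C@@H]1C[C@H](C)[C@H]2CC(=O)C(C)=C2C[C@@H]1C(C)(C)OC(C)=O | target

**Step count and risks**

Total step count: 8. Longest linear sequence: 8 steps (1 to 14).

Steps most likely to fail:

1. Step 6. The seven-membered closure may be outrun by plain acid hydration of the prenyl alkene or by acid-induced aldol chemistry of the aldehyde, and the facial selectivity at C8 (pseudo-axial against pseudo-equatorial carbonyl oxygen) may be low. The fallback sets out from 11 and comes back at 13. Me2AlCl in CH2Cl2 at −78 °C should close the same C7–C8 bond by a concerted carbonyl-ene reaction (hydrogen transfer from a C11 methyl group to oxygen, no free cation, no water). With the aluminium-bound oxygen pseudo-equatorial, the expected product is the 8-epimeric isopropenyl alcohol (1R,7R,8S,10S)-8-hydroxyguaia-4,11(12)-dien-3-one F1; the geometry at C7 is that of 12, and the descriptor changes only because C11 has lost its oxygen. Mitsunobu esterification with propionic acid (PPh3, DIAD, toluene) inverts C8 and installs the ester in one operation, giving (1R,7R,8R,10S)-3-oxoguaia-4,11(12)-dien-8-yl propanoate F2. Markovnikov hydration of the isopropenyl group (Co(acac)2, PhSiH3, O2, iPrOH) then gives 13.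

2. Step 2. The open transition state may give low simple diastereoselectivity (C1 against C10 topicity), and the electron-rich cyclopentadiene may undergo 1,5-hydrogen shift or [4+2] closure onto the iminium ion before the conjugate addition is complete. The fallback sets out from 1 and comes back at 6. The lithium enolate 2 is added to 3,3-diethoxypropanal (THF, −78 °C) to give the aldol 5-(3,3-diethoxy-1-hydroxypropyl)-3-ethoxy-2-methylcyclopent-2-en-1-one F3 as a diastereomer mixture. MsCl/Et3N converts it into 3,3-diethoxy-1-(4-ethoxy-3-methyl-2-oxocyclopent-3-en-1-yl)propyl methanesulfonate F4, and DBU eliminates this to the exocyclic enone (5E)-5-(3,3-diethoxypropylidene)-3-ethoxy-2-methylcyclopent-2-en-1-one F5. Copper-catalysed enantioselective conjugate addition of Me2Zn (Cu(OTf)2, chiral phosphoramidite ligand of the enantiomer that gives the S centre) sets C10 under catalyst control without any silyl diene. C1, still α to the ketone, is adjusted by DBU equilibration; the epimer (5S)-5-[(2S)-4,4-diethoxybutan-2-yl]-3-ethoxy-2-methylcyclopent-2-en-1-one F6 is separated and returned to the equilibration, which gives 6.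

3. Step 8. The Lewis acid may ionise the tertiary C11 carbinol with elimination to the alkene, or the neighbouring C8 ester may take part and scramble the two acyl groups. The fallback sets out from 12 and comes back at 14. TESCl/imidazole (CH2Cl2, 0 °C) should silylate only the secondary hydroxyl to give (1R,7S,8R,10S)-11-hydroxy-8-(triethylsilyloxy)guai-4-en-3-one F7. With no neighbouring ester present, the tertiary hydroxyl is acetylated under nucleophilic catalysis (Ac2O, Et3N, DMAP, 50 °C) to give (1R,7S,8R,10S)-3-oxo-8-(triethylsilyloxy)guai-4-en-11-yl acetate F8. HF·pyridine (THF, 0 °C) removes the silyl group to give (1R,7S,8R,10S)-8-hydroxy-3-oxoguai-4-en-11-yl acetate F9, and propionylation under the conditions of step 7 gives 14.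

Further compounds

F1 | step 6 | (1R,7R,8S,10S)-8-hydroxyguaia-4,11(12)-dien-3-one | O[C@H]1C[C@H](C)[C@H]2CC(=O)C(C)=C2C[C@@H]1C(C)=C
F2 | step 6 | (1R,7R,8R,10S)-3-oxoguaia-4,11(12)-dien-8-yl propanoate | CCC(=O)O[C@@H]1C[C@H](C)[C@H]2CC(=O)C(C)=C2C[C@@H]1C(C)=C
F3 | step 2 | 5-(3,3-diethoxy-1-hydroxypropyl)-3-ethoxy-2-methylcyclopent-2-en-1-one (diastereomer mixture) | CCOC1=C(C)C(=O)C(C1)C(O)CC(OCC)OCC
F4 | step 2 | 3,3-diethoxy-1-(4-ethoxy-3-methyl-2-oxocyclopent-3-en-1-yl)propyl methanesulfonate (diastereomer mixture) | CCOC1=C(C)C(=O)C(C1)C(OS(C)(=O)=O)CC(OCC)OCC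
F5 | step 2 | (5E)-5-(3,3-diethoxypropylidene)-3-ethoxy-2-methylcyclopent-2-en-1-one | CCOC1=C(C)C(=O)/C(=C/CC(OCC)OCC)C1
F6 | step 2 | (5S)-5-[(2S)-4,4-diethoxybutan-2-yl]-3-ethoxy-2-methylcyclopent-2-en-1-one (C1 epimer of 6) | CCOC1=C(C)C(=O)[C@H]([C@@H](C)CC(OCC)OCC)C1
F7 | step 8 | (1R,7S,8R,10S)-11-hydroxy-8-(triethylsilyloxy)guai-4-en-3-one | CC[Si](CC)(CC)O[C@@H]1C[C@H](C)[C@H]2CC(=O)C(C)=C2C[C@@H]1C(C)(C)O
F8 | step 8 | (1R,7S,8R,10S)-3-oxo-8-(triethylsilyloxy)guai-4-en-11-yl acetate | CC[Si](CC)(CC)O[C@@H]1C[C@H](C)[C@H]2CC(=O)C(C)=C2C[C@@H]1C(C)(C)OC(C)=O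
F9 | step 8 | (1R,7S,8R,10S)-8-hydroxy-3-oxoguai-4-en-11-yl acetate | O[C@@H]1C[C@H](C)[C@H]2CC(=O)C(C)=C2C[C@@H]1C(C)(C)OC(C)=O
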